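The synthesis rests on one lactone: C1 (ester carbonyl), C2 (aryl-bearing), C3 (benzyl-bearing), C4 (acid carbon) and the C4 oxygen are the five ring atoms of a cis-3-aryl-4-benzyl-γ-butyrolactone with C1 as its carbonyl. An enantioselective palladium cyclocarbonylation closes this ring from a Z-allylic alcohol and CO. In one operation it forms C2–C1 and C1–O, sets C2 and C3 by syn addition, and leaves C1 and C4 chemically distinct. The precursor is a Z-trisubstituted styrenyl primary alcohol carrying the prenyl group and two aryl triisopropylsilyl ethers, which are used because they should outlast the later hydroxide ring opening, where aryl tert-butyldimethylsilyl ethers would not.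

Key step: step 9

Assumption: the sense of induction of a chiral 1,4-bisphosphine on this trisubstituted styrenyl alcohol cannot be assigned in advance, so the ligand antipode that gives the (3S,4S) lactone is fixed in a first small-scale run with both antipodes.

Step 1
Reactants: 1 4-hydroxybenzaldehyde; 2 1-bromo-3-methylbut-2-ene
Product: 3 4-hydroxy-3-(3-methylbut-2-enyl)benzaldehyde
Conditions: KOH, H2O, rt
Reagents that add atoms: none
Why: Phenoxide C-alkylation in water, where hydrogen bonding to the phenoxide oxygen steers the allylic bromide to the ortho carbon (para is blocked), should give the ortho-prenyl phenol, separable from the O-prenyl ether by chromatography.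

Step 2
Reactants: 3 4-hydroxy-3-(3-methylbut-2-enyl)benzaldehyde
Product: 4 3-(3-methylbut-2-enyl)-4-(triisopropylsilyloxy)benzaldehyde
Conditions: TIPSCl, imidazole, DMF, rt
Reagents that add atoms: chlorotriisopropylsilane, CC(C)[Si](Cl)(C(C)C)C(C)C
Why: Imidazole-promoted O-silylation of the acidic para-formyl phenol is routine and installs an aryl silyl ether that is robust to base, hydride and fluoride-free conditions.

Step 3
Reactants: 4 3-(3-methylbut-2-enyl)-4-(triisopropylsilyloxy)benzaldehyde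
Product: 5 [3-(3-methylbut-2-enyl)-4-(triisopropylsilyloxy)phenyl]methanol
Conditions: NaBH4, MeOH, 0 °C
Reagents that add atoms: none
Why: Borohydride reduction of the aryl aldehyde touches neither the isolated alkene nor the hindered silyl ether.

Step 4
Reactants: 5 [3-(3-methylbut-2-enyl)-4-(triisopropylsilyloxy)phenyl]methanol
Product: 6 [4-(bromomethyl)-2-(3-methylbut-2-enyl)phenoxy]triisopropylsilane
Conditions: CBr4, PPh3, CH2Cl2, 0 °C
Reagents that add atoms: tetrabromomethane, BrC(Br)(Br)Br
Why: The Appel reaction converts the benzylic alcohol to the bromide under neutral conditions, so no HBr adds to the prenyl alkene; the electron-rich bromide is used promptly.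

Step 5
Reactants: 7 methyl bis(2,2,2-trifluoroethyl)phosphonoacetate; 6 [4-(bromomethyl)-2-(3-methylbut-2-enyl)phenoxy]triisopropylsilane
Product: 8 methyl 2-[bis(2,2,2-trifluoroethoxy)phosphoryl]-3-[3-(3-methylbut-2-enyl)-4-(triisopropylsilyloxy)phenyl]propanoate (racemic)
Conditions: NaH, 7 (1.5 equiv), DMF, 0 °C; then 6, 0 °C to rt
Reagents that add atoms: none
Why: SN2 C-alkylation of the stabilised phosphonoacetate carbanion by a reactive benzylic bromide, with excess 7 to suppress dialkylation; the new centre is racemic and is destroyed in step 7.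

Step 6
Reactants: 1 4-hydroxybenzaldehyde
Product: 9 4-(triisopropylsilyloxy)benzaldehyde
Conditions: TIPSCl, imidazole, DMF, rt
Reagents that add atoms: chlorotriisopropylsilane, CC(C)[Si](Cl)(C(C)C)C(C)C
Why: The same imidazole-promoted phenol silylation as in step 2.

Step 7
Reactants: 8 methyl 2-[bis(2,2,2-trifluoroethoxy)phosphoryl]-3-[3-(3-methylbut-2-enyl)-4-(triisopropylsilyloxy)phenyl]propanoate; 9 4-(triisopropylsilyloxy)benzaldehyde
Product: 10 methyl (Z)-2-[[3-(3-methylbut-2-enyl)-4-(triisopropylsilyloxy)phenyl]methyl]-3-[4-(triisopropylsilyloxy)phenyl]prop-2-enoate (aryl cis to the ester)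
Conditions: KHMDS, 18-crown-6, THF, −78 °C; then 9, −78 to −40 °C
Reagents that add atoms: none
Why: In the Still–Gennari olefination the electron-poor trifluoroethyl phosphonate and the dissociated potassium counter-ion make collapse of the kinetic adduct fast and irreversible, which should place the aryl group cis to the ester; the minor geometric isomer is removed by chromatography.

Step 8
Reactants: 10 methyl (Z)-2-[[3-(3-methylbut-2-enyl)-4-(triisopropylsilyloxy)phenyl]methyl]-3-[4-(triisopropylsilyloxy)phenyl]prop-2-enoate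
Product: 11 (Z)-2-[[3-(3-methylbut-2-enyl)-4-(triisopropylsilyloxy)phenyl]methyl]-3-[4-(triisopropylsilyloxy)phenyl]prop-2-en-1-ol (aryl cis to CH2OH)
Conditions: DIBAL-H, CH2Cl2, −78 °C; Rochelle salt
Reagents that add atoms: none
Why: DIBAL-H reduces the enoate 1,2 to the allylic alcohol at low temperature without touching the alkene geometry or the silyl ethers.

Step 9
Reactants: 11 (Z)-2-[[3-(3-methylbut-2-enyl)-4-(triisopropylsilyloxy)phenyl]methyl]-3-[4-(triisopropylsilyloxy)phenyl]prop-2-en-1-ol
Product: 12 (3S,4S)-4-[[3-(3-methylbut-2-enyl)-4-(triisopropylsilyloxy)phenyl]methyl]-3-[4-(triisopropylsilyloxy)phenyl]oxolan-2-one (cis)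
Conditions: Pd2(dba)3·CHCl3 (cat.), BICP [2,2'-bis(diphenylphosphino)-1,1'-bicyclopentyl, antipode per the assumption], CO/H2 (1:1, ca. 50 bar), CH2Cl2, 80 °C
Reagents that add atoms: carbon monoxide, [C-]#[O+]
Why: Under CO/H2 the bisphosphine–palladium hydride should add syn across the C2=C3 styrenyl bond of 11 with hydrogen to C3 and palladium to benzylic C2, CO then inserts into the C2–Pd bond with retention, and the C4 hydroxyl cleaves the acyl–palladium bond to release 12 and regenerate the hydride. The closest known reaction type is the palladium/1,4-bisphosphine cyclocarbonylation of β,γ-substituted allylic alcohols to α,β-disubstituted γ-butyrolactones, including its enantioselective variant; a primary carbinol beside a second trisubstituted alkene extends that substrate range. The one ring closes by a 5-exo-trig acyl substitution, the hydroxyl oxygen attacking the exocyclic C1=O of the acyl-palladium. C2 (lactone C3) is set by the alkene face that the chiral bisphosphine selects in the hydropalladation, and C3 (lactone C4) is set relative to it by the syn delivery of hydrogen, so the Z geometry of 11 becomes the cis lactone and the ligand antipode decides (3S,4S) against (3R,4R). The step needs regiocontrol, retention of alkene geometry before insertion and chemoselectivity over the prenyl alkene: π-benzyl stabilisation and the fact that only an acyl on C2 can be captured by the tether in a five-membered ring secure the first, the single hydrogen on C3 lets hydropalladation reverse without E/Z scrambling, and the prenyl alkene is unconjugated and has no hydroxyl to capture an acyl. Neutral, base-free conditions should keep the epimerisable cis α-aryl centre intact.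

Step 10
Reactants: 12 (3S,4S)-4-[[3-(3-methylbut-2-enyl)-4-(triisopropylsilyloxy)phenyl]methyl]-3-[4-(triisopropylsilyloxy)phenyl]oxolan-2-one
Product: 14 methyl (2S,3S)-4-hydroxy-3-[[3-(3-methylbut-2-enyl)-4-(triisopropylsilyloxy)phenyl]methyl]-2-[4-(triisopropylsilyloxy)phenyl]butanoate, via ring-opened potassium carboxylate 13 (not isolated)
Conditions: KOH (1.0 equiv), THF/H2O, 0 °C; concentrate; MeI, DMF, 0 °C; cold neutral work-up, used at once
Reagents that add atoms: potassium hydroxide, [K+].[OH-]; iodomethane, CI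
Why: Saponification then carboxylate SN2 O-methylation: hydroxide attack on the lactone carbonyl should outrun α-deprotonation, the resulting carboxylate is no longer enolisable at C2, and methylation needs neither acid nor alkoxide, so both centres and the hindered aryl silyl ethers should survive.

Step 11
Reactants: 14 methyl (2S,3S)-4-hydroxy-3-[[3-(3-methylbut-2-enyl)-4-(triisopropylsilyloxy)phenyl]methyl]-2-[4-(triisopropylsilyloxy)phenyl]butanoate
Product: 15 methyl (2S,3S)-3-formyl-4-[3-(3-methylbut-2-enyl)-4-(triisopropylsilyloxy)phenyl]-2-[4-(triisopropylsilyloxy)phenyl]butanoate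
Conditions: Dess–Martin periodinane, pyridine, CH2Cl2, 0 °C
Reagents that add atoms: none
Why: The pyridine-buffered Dess–Martin oxidation is fast and near neutral, so it should remove the γ-hydroxyl before it can re-close onto C1 and should not enolise C2 or C3.

Step 12
Reactants: 15 methyl (2S,3S)-3-formyl-4-[3-(3-methylbut-2-enyl)-4-(triisopropylsilyloxy)phenyl]-2-[4-(triisopropylsilyloxy)phenyl]butanoate
Product: 16 (2S,3S)-4-methoxy-2-[[3-(3-methylbut-2-enyl)-4-(triisopropylsilyloxy)phenyl]methyl]-4-oxo-3-[4-(triisopropylsilyloxy)phenyl]butanoic acid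
Conditions: NaClO2, NaH2PO4, 2-methylbut-2-ene (large excess), t-BuOH/H2O, 0 °C
Reagents that add atoms: sodium chlorite, [Na+].[O-]Cl=O
Why: The Pinnick oxidation takes the aldehyde to the acid at mildly acidic pH without epimerisation, while the excess scavenger alkene consumes hypochlorous acid before it can reach the prenyl group or the silyloxy arenes.

Step 13
Reactants: 16 (2S,3S)-4-methoxy-2-[[3-(3-methylbut-2-enyl)-4-(triisopropylsilyloxy)phenyl]methyl]-4-oxo-3-[4-(triisopropylsilyloxy)phenyl]butanoic acid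
Product: 17 asperteretal G2, (2S,3S)-2-[[4-hydroxy-3-(3-methylbut-2-enyl)phenyl]methyl]-3-(4-hydroxyphenyl)-4-methoxy-4-oxobutanoic acid
Conditions: TBAF, AcOH (1:1), THF, 0 °C
Reagents that add atoms: none
Why: Fluoride cleavage of the two aryl Si–O bonds, buffered with acetic acid, should free both phenols without enolising C2, hydrolysing the methyl ester or exposing the ortho-prenyl phenol to the strong acid that would close a chroman.

Compound list
1 | 4-hydroxybenzaldehyde | O=Cc1ccc(O)cc1 | starting material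
2 | 1-bromo-3-methylbut-2-ene | CC(C)=CCBr | starting material
3 | 4-hydroxy-3-(3-methylbut-2-enyl)benzaldehyde | O=Cc1ccc(O)c(CC=C(C)C)c1 | intermediate
4 | 3-(3-methylbut-2-enyl)-4-(triisopropylsilyloxy)benzaldehyde | O=Cc1ccc(O[Si](C(C)C)(C(C)C)C(C)C)c(CC=C(C)C)c1 | intermediate
5 | [3-(3-methylbut-2-enyl)-4-(triisopropylsilyloxy)phenyl]methanol | OCc1ccc(O[Si](C(C)C)(C(C)C)C(C)C)c(CC=C(C)C)c1 | intermediate
6 | [4-(bromomethyl)-2-(3-methylbut-2-enyl)phenoxy]triisopropylsilane | BrCc1ccc(O[Si](C(C)C)(C(C)C)C(C)C)c(CC=C(C)C)c1 | intermediate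
7 | methyl bis(2,2,2-trifluoroethyl)phosphonoacetate | COC(=O)CP(=O)(OCC(F)(F)F)OCC(F)(F)F | starting material
8 | methyl 2-[bis(2,2,2-trifluoroethoxy)phosphoryl]-3-[3-(3-methylbut-2-enyl)-4-(triisopropylsilyloxy)phenyl]propanoate (racemic) | COC(=O)C(Cc1ccc(O[Si](C(C)C)(C(C)C)C(C)C)c(CC=C(C)C)c1)P(=O)(OCC(F)(F)F)OCC(F)(F)F | intermediate
9 | 4-(triisopropylsilyloxy)benzaldehyde | O=Cc1ccc(O[Si](C(C)C)(C(C)C)C(C)C)cc1 | intermediate
10 | methyl (Z)-2-[[3-(3-methylbut-2-enyl)-4-(triisopropylsilyloxy)phenyl]methyl]-3-[4-(triisopropylsilyloxy)phenyl]prop-2-enoate | COC(=O)/C(Cc1ccc(O[Si](C(C)C)(C(C)C)C(C)C)c(CC=C(C)C)c1)=C\c1ccc(O[Si](C(C)C)(C(C)C)C(C)C)cc1 | intermediate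
11 | (Z)-2-[[3-(3-methylbut-2-enyl)-4-(triisopropylsilyloxy)phenyl]methyl]-3-[4-(triisopropylsilyloxy)phenyl]prop-2-en-1-ol | OC/C(Cc1ccc(O[Si](C(C)C)(C(C)C)C(C)C)c(CC=C(C)C)c1)=C\c1ccc(O[Si](C(C)C)(C(C)C)C(C)C)cc1 | intermediate
12 | (3S,4S)-4-[[3-(3-methylbut-2-enyl)-4-(triisopropylsilyloxy)phenyl]methyl]-3-[4-(triisopropylsilyloxy)phenyl]oxolan-2-one | O=C1[C@H](c2ccc(O[Si](C(C)C)(C(C)C)C(C)C)cc2)[C@H](Cc2ccc(O[Si](C(C)C)(C(C)C)C(C)C)c(CC=C(C)C)c2)CO1 | intermediate
13 | potassium (2S,3S)-4-hydroxy-3-[[3-(3-methylbut-2-enyl)-4-(triisopropylsilyloxy)phenyl]methyl]-2-[4-(triisopropylsilyloxy)phenyl]butanoate | [K+].[O-]C(=O)[C@H](c1ccc(O[Si](C(C)C)(C(C)C)C(C)C)cc1)[C@H](Cc1ccc(O[Si](C(C)C)(C(C)C)C(C)C)c(CC=C(C)C)c1)CO | intermediate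
14 | methyl (2S,3S)-4-hydroxy-3-[[3-(3-methylbut-2-enyl)-4-(triisopropylsilyloxy)phenyl]methyl]-2-[4-(triisopropylsilyloxy)phenyl]butanoate | COC(=O)[C@H](c1ccc(O[Si](C(C)C)(C(C)C)C(C)C)cc1)[C@H](Cc1ccc(O[Si](C(C)C)(C(C)C)C(C)C)c(CC=C(C)C)c1)CO | intermediate
15 | methyl (2S,3S)-3-formyl-4-[3-(3-methylbut-2-enyl)-4-(triisopropylsilyloxy)phenyl]-2-[4-(triisopropylsilyloxy)phenyl]butanoate | COC(=O)[C@H](c1ccc(O[Si](C(C)C)(C(C)C)C(C)C)cc1)[C@H](Cc1ccc(O[Si](C(C)C)(C(C)C)C(C)C)c(CC=C(C)C)c1)C=O | intermediate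
16 | (2S,3S)-4-methoxy-2-[[3-(3-methylbut-2-enyl)-4-(triisopropylsilyloxy)phenyl]methyl]-4-oxo-3-[4-(triisopropylsilyloxy)phenyl]butanoic acid | COC(=O)[C@H](c1ccc(O[Si](C(C)C)(C(C)C)C(C)C)cc1)[C@H](Cc1ccc(O[Si](C(C)C)(C(C)C)C(C)C)c(CC=C(C)C)c1)C(=O)O | intermediate
17 | asperteretal G2, (2S,3S)-2-[[4-hydroxy-3-(3-methylbut-2-enyl)phenyl]methyl]-3-(4-hydroxyphenyl)-4-methoxy-4-oxobutanoic acid | COC(=O)[C@H](c1ccc(O)cc1)[C@H](Cc1ccc(O)c(CC=C(C)C)c1)C(=O)O | target

Total step count: 13. Longest linear sequence: 12 steps (steps 1–5 and 7–13); step 6 is a one-step branch.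

Steps most likely to fail

Step 9. The catalyst may discriminate poorly between the alkene faces. The palladium hydride may also be diverted into redox isomerisation of the primary allylic alcohol, ionisation of its C–O bond, or migration of the prenyl double bond. The fallback builds the lactone by auxiliary control, setting out from bromide 6 and coming back at lactone 12. Mono-tert-butyl succinate is coupled through its pivaloyl mixed anhydride to (S)-4-benzyloxazolidin-2-one to give (S)-4-benzyl-3-(4-tert-butoxy-4-oxobutanoyl)oxazolidin-2-one F1. Its sodium Z-enolate (NaHMDS, THF, −78 °C) is benzylated by 6 on the face away from the auxiliary benzyl group (Evans alkylation) to give tert-butyl (3S)-4-[(4S)-4-benzyl-2-oxo-1,3-oxazolidin-3-yl]-3-[[3-(3-methylbut-2-enyl)-4-(triisopropylsilyloxy)phenyl]methyl]-4-oxobutanoate F2. LiBH4 (THF, 0 °C) removes the auxiliary reductively to give tert-butyl (3S)-4-hydroxy-3-[[3-(3-methylbut-2-enyl)-4-(triisopropylsilyloxy)phenyl]methyl]butanoate F3, which catalytic KOt-Bu in THF closes to (4S)-4-[[3-(3-methylbut-2-enyl)-4-(triisopropylsilyloxy)phenyl]methyl]oxolan-2-one F4. Palladium-catalysed α-arylation of its lithium enolate with (4-bromophenoxy)triisopropylsilane (LiHMDS, Pd(dba)2, P(t-Bu)3, toluene) should give mainly the trans lactone (3R,4S)-4-[[3-(3-methylbut-2-enyl)-4-(triisopropylsilyloxy)phenyl]methyl]-3-[4-(triisopropylsilyloxy)phenyl]oxolan-2-one F5. Deprotonation with LDA at −78 °C and kinetic protonation by a hindered phenol, from the face opposite the C4 benzyl group, should then turn the aryl group cis and give 12.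

Step 10. Hydroxide may epimerise C2 before it opens the ring, the γ-hydroxy methyl ester may re-close to the lactone before it is oxidised, or an aryl silyl ether may be lost. The fallback never frees the hydroxy ester; it sets out from the potassium carboxylate 13 and comes back at aldehyde 15, bypassing step 11. The salt 13 is silylated on both oxygens (TESCl, imidazole, DMF, 0 °C) to give triethylsilyl (2S,3S)-3-[[3-(3-methylbut-2-enyl)-4-(triisopropylsilyloxy)phenyl]methyl]-4-(triethylsilyloxy)-2-[4-(triisopropylsilyloxy)phenyl]butanoate F6. Its silyl ester hydrolyses on buffered aqueous work-up to (2S,3S)-3-[[3-(3-methylbut-2-enyl)-4-(triisopropylsilyloxy)phenyl]methyl]-4-(triethylsilyloxy)-2-[4-(triisopropylsilyloxy)phenyl]butanoic acid F7. Trimethylsilyldiazomethane (toluene/MeOH, 0 °C) gives the stable, purifiable methyl (2S,3S)-3-[[3-(3-methylbut-2-enyl)-4-(triisopropylsilyloxy)phenyl]methyl]-4-(triethylsilyloxy)-2-[4-(triisopropylsilyloxy)phenyl]butanoate F8. Swern conditions (oxalyl chloride, DMSO, CH2Cl2, −78 to −40 °C, then Et3N) oxidise the primary triethylsilyl ether directly to aldehyde 15.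

Step 7. The olefination may give insufficient kinetic Z selectivity with the α-benzyl phosphonate and the electron-rich aldehyde, and any E isomer carried forward would end as the trans lactone. The fallback fixes the geometry by a stereospecific syn addition to an alkyne; it sets out from aldehyde 9 (with bromide 6) and comes back at ester 10, replacing steps 5 and 7. Ramirez olefination of 9 (CBr4, PPh3, CH2Cl2, 0 °C) gives [4-(2,2-dibromoethenyl)phenoxy]triisopropylsilane F9. n-BuLi (2 equiv, THF, −78 °C) followed by methyl chloroformate (Corey–Fuchs sequence) gives methyl 3-[4-(triisopropylsilyloxy)phenyl]prop-2-ynoate F10. Pd(PPh3)4-catalysed hydrostannation with Bu3SnH adds hydrogen and tin syn, with tin α to the ester, to give methyl (E)-2-(tributylstannyl)-3-[4-(triisopropylsilyloxy)phenyl]prop-2-enoate F11, in which aryl and ester are already cis. Stille coupling with 6 (Pd2(dba)3, AsPh3, CuI, DMF) proceeds with retention at the vinyl carbon and should deliver 10.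

Further compounds
F1 | step 9 | (S)-4-benzyl-3-(4-tert-butoxy-4-oxobutanoyl)oxazolidin-2-one | CC(C)(C)OC(=O)CCC(=O)N1[C@@H](Cc2ccccc2)COC1=O
F2 | step 9 | tert-butyl (3S)-4-[(4S)-4-benzyl-2-oxo-1,3-oxazolidin-3-yl]-3-[[3-(3-methylbut-2-enyl)-4-(triisopropylsilyloxy)phenyl]methyl]-4-oxobutanoate | CC(C)(C)OC(=O)C[C@H](Cc1ccc(O[Si](C(C)C)(C(C)C)C(C)C)c(CC=C(C)C)c1)C(=O)N1[C@@H](Cc2ccccc2)COC1=O
F3 | step 9 | tert-butyl (3S)-4-hydroxy-3-[[3-(3-methylbut-2-enyl)-4-(triisopropylsilyloxy)phenyl]methyl]butanoate | CC(C)(C)OC(=O)C[C@H](Cc1ccc(O[Si](C(C)C)(C(C)C)C(C)C)c(CC=C(C)C)c1)CO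
F4 | step 9 | (4S)-4-[[3-(3-methylbut-2-enyl)-4-(triisopropylsilyloxy)phenyl]methyl]oxolan-2-one | O=C1C[C@H](Cc2ccc(O[Si](C(C)C)(C(C)C)C(C)C)c(CC=C(C)C)c2)CO1
F5 | step 9 | (3R,4S)-4-[[3-(3-methylbut-2-enyl)-4-(triisopropylsilyloxy)phenyl]methyl]-3-[4-(triisopropylsilyloxy)phenyl]oxolan-2-one | O=C1[C@@H](c2ccc(O[Si](C(C)C)(C(C)C)C(C)C)cc2)[C@H](Cc2ccc(O[Si](C(C)C)(C(C)C)C(C)C)c(CC=C(C)C)c2)CO1
F6 | step 10 | triethylsilyl (2S,3S)-3-[[3-(3-methylbut-2-enyl)-4-(triisopropylsilyloxy)phenyl]methyl]-4-(triethylsilyloxy)-2-[4-(triisopropylsilyloxy)phenyl]butanoate | CC[Si](CC)(CC)OC(=O)[C@H](c1ccc(O[Si](C(C)C)(C(C)C)C(C)C)cc1)[C@H](Cc1ccc(O[Si](C(C)C)(C(C)C)C(C)C)c(CC=C(C)C)c1)CO[Si](CC)(CC)CC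
F7 | step 10 | (2S,3S)-3-[[3-(3-methylbut-2-enyl)-4-(triisopropylsilyloxy)phenyl]methyl]-4-(triethylsilyloxy)-2-[4-(triisopropylsilyloxy)phenyl]butanoic acid | OC(=O)[C@H](c1ccc(O[Si](C(C)C)(C(C)C)C(C)C)cc1)[C@H](Cc1ccc(O[Si](C(C)C)(C(C)C)C(C)C)c(CC=C(C)C)c1)CO[Si](CC)(CC)CC
F8 | step 10 | methyl (2S,3S)-3-[[3-(3-methylbut-2-enyl)-4-(triisopropylsilyloxy)phenyl]methyl]-4-(triethylsilyloxy)-2-[4-(triisopropylsilyloxy)phenyl]butanoate | COC(=O)[C@H](c1ccc(O[Si](C(C)C)(C(C)C)C(C)C)cc1)[C@H](Cc1ccc(O[Si](C(C)C)(C(C)C)C(C)C)c(CC=C(C)C)c1)CO[Si](CC)(CC)CC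
F9 | step 7 | [4-(2,2-dibromoethenyl)phenoxy]triisopropylsilane | BrC(Br)=Cc1ccc(O[Si](C(C)C)(C(C)C)C(C)C)cc1
F10 | step 7 | methyl 3-[4-(triisopropylsilyloxy)phenyl]prop-2-ynoate | COC(=O)C#Cc1ccc(O[Si](C(C)C)(C(C)C)C(C)C)cc1
F11 | step 7 | methyl (E)-2-(tributylstannyl)-3-[4-(triisopropylsilyloxy)phenyl]prop-2-enoate | COC(=O)/C([Sn](CCCC)(CCCC)CCCC)=C\c1ccc(O[Si](C(C)C)(C(C)C)C(C)C)cc1
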